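## Analysis of the target

The target, C28H30O7, is a depsidone. A benzoate ring (ring A) and a phenol ring (ring B) are joined by a diaryl ether oxygen and by an aryl ester, which together close a seven-membered dioxepinone ring; ring B also carries a fused 2,2-dimethyl-2H-pyran, and each benzene ring carries one prenyl group. Positions are numbered as follows: in ring A, A1 bears the ether oxygen, A2 the prenyl group, A3 a hydroxyl, A4 hydrogen, A5 a hydroxyl and A6 the lactone carbonyl; in ring B, B1 bears the prenyl group, B2 a hydroxyl, B3 the pyran oxygen, B4 the pyran carbon, B5 the ester oxygen and B6 the ether oxygen. There is no stereocentre and no stereogenic double bond, so the problem is purely one of regiochemistry on a hexasubstituted ring B and a pentasubstituted ring A. The sensitive groups are the two ortho-prenyl phenols (acid closes them to chromans), the chromene, the electron-rich tetraoxygenated ring B (easily oxidised to a quinone) and the aryl lactone (opened by bases and nucleophiles); once the lactone is open, the 2,4,6-trioxygenated benzoic acid decarboxylates readily. The hardest bond is the ether A1–O–B6, whose oxygen has four ortho neighbours (prenyl on A2, carboxyl on A6, prenyl on B1, oxygen on B5), so coupling two finished rings is unattractive. The plan rests on the pattern of ring A: oxygens on A3 and A5 with the carboxyl on A6 make a β-resorcylate, the carbons A2–A5 map onto a prenylated 1,3-dioxygenated diene, and A1 with A6 map onto an alkynoate whose β-carbon already carries the ether oxygen. The crowded ether can therefore be made on an sp carbon before ring A exists.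

## Retrosynthetic reasoning

**Lactone (25 to 24).** The last bond made is the ester bond between the carboxyl carbon on A6 and the oxygen on B5. It is cut first because the aryl lactone is the group least able to survive the rest of the chemistry. Its formation needs no differentiation among the four phenols of seco acid 24, since only the B5 hydroxyl can reach the carboxyl through a seven-membered transition state. The forward reaction has to activate the acid without acylating the other phenols intermolecularly.

**Order of unmasking (24 to 23 to 22).** Acid 24 is traced back to allyl ester 23 and this to bis(methoxymethyl) ether 22. The order matters: 24 is a 2,4,6-trioxygenated benzoic acid that would decarboxylate under the protic acid needed to remove the acetal ethers. These are therefore removed while the carboxyl is still an ester, and the allyl group is taken off afterwards under neutral conditions with zerovalent palladium. An allyl ester is chosen because saponifying a di-ortho-substituted benzoate would need conditions that the prenyl phenols and the ether would not tolerate.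

**Ring A (22 to 5 and 20).** Ring A of 22 is cut at A1–A2 and A5–A6. This returns diene 5, which holds A2 to A5 with the prenyl group on its terminus and both oxygens in place, and ynoate 20, which holds A6 with its carboxyl and A1 with the ether oxygen. Cutting here and not at the ether C–O bond means the oxygen between the rings is attached to a linear sp carbon when it is made. The five substituents of ring A are then placed by the polarity of the two partners, not by substitution on a benzene ring. The forward step has to be regioselective (prenyl terminus to the oxygen-bearing alkyne carbon) and must be followed by aromatisation through loss of the ketal methoxy group and the silyl groups.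

**Ynoate (20 to 16 and 17; 16 to 14 and 15).** Ynoate 20 is cut between the alkyne and the ester carbon, giving chloroformate 17 and acetylide 19. The acetylide comes from dichlorovinyl ether 16 by elimination to chloroalkyne 18 and halogen–metal exchange. Ether 16 is cut at its O–C(vinyl) bond to phenol 14 and trichloroethylene 15. Both bonds are made on an unhindered two-carbon unit, and ring B has no free position at which a strong base could metalate.

**Differentiating the ring B oxygens (14 to 13 to 11 to 10).** Phenol 14 has four ring oxygens that end up in three different roles. The C6 oxygen is carried as an allyl ether (13), and the two acetal ethers are traced back through hydroquinone 12 to the two carbonyl groups of quinone 11. In hydroxyquinone 10 the three oxygens already differ by oxidation state: the hydroxyl is alkylated before reduction and the two carbonyl oxygens are protected after it. No selective reaction among like phenols is needed.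

**Prenyl group on B1 (10 to 9 and 2).** The prenyl group is cut from the ring carbon lying between the hydroxyl and a carbonyl of 9. This is the central carbon of a vinylogous acid and the only nucleophilic carbon of 9, so bromide 2 can be attached without a directing group.

**Pyran ring (9 to 6 and 7).** The pyran of 9 is cut at the C4–C4a and O1–C2 bonds, leading to quinone 6 and enal 7 by way of condensation product 8. Quinone 6 already holds the four oxygens of ring B in the 1,2,4,5 relationship and two nucleophilic CH positions para to one another, which become B4 and B1.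

**Diene (5 to 4 to 3 to 1 and 2).** Diene 5 is the double silyl enol ether of keto ester 3, reached through mono-silylated 4. Keto ester 3 is cut between its γ-carbon and the prenyl CH2, giving acetoacetate 1 and bromide 2.

## Alternatives that were turned down

Alternative 1: Anionic closure of the lactone by an aryllithium.
- **Disconnection:** the bond between A6 and the lactone carbonyl carbon. The carbonyl is stored as a phenyl carbonate on the B5 oxygen and A6 carries iodine, in a preformed diaryl ether (compound A1, with a second phenyl carbonate on the B2 oxygen and methoxymethyl ethers on A3 and A5).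
- **Forward key step:** iodine–lithium exchange with tert-butyllithium at low temperature gives the A6 aryllithium, which attacks the B5 carbonate through a seven-membered transition state and expels phenoxide, giving the protected depsidone compound A2.
- **For:** the carbonyl carbon and the seven-membered ring arrive in one fast intramolecular step. No free trioxygenated benzoic acid and no polyphenolic seco acid ever exist. The exchange temperature is compatible with prenyl groups and the chromene.
- **Against:** the step presupposes the tetra-ortho-substituted ether, so the hardest bond is moved into the synthesis of compound A1 and still has to be made by coupling two fully substituted rings. Ring A of compound A1 is a pentasubstituted iodoarene whose prenyl group must sit on A2 and not on the more nucleophilic A4 between the two ether oxygens. The tetrahedral intermediate can expel the ring B aryloxide instead of phenoxide. The B2 carbonate left in compound A2 must be removed by a base or nucleophile in the presence of the lactone, which is an aryl ester of the same kind.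
- **Comparison:** on the ring-closing event this alternative is stronger than the chosen route, which ends with a carbodiimide lactonisation of an unprotected tetraphenolic acid. The chosen route offers in return that the crowded ether and the substitution pattern of ring A are both fixed by the way two acyclic partners join, so no hindered aryl–oxygen coupling is needed.

Alternative 2: Ring A as an aryne that takes up a phenoxide and carbon dioxide.
- **Disconnection:** the A1–O bond and the A6–carboxyl bond in one operation. Ring A is the A1/A6 aryne released from silylaryl triflate compound A3; ring B is the phenoxide of 14.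
- **Forward key step:** fluoride (CsF) generates the aryne, the phenoxide adds at A1, and the A6 aryl anion is trapped by carbon dioxide, giving diaryl ether acid compound A4, the tetrakis(methoxymethyl) ether of seco acid 24.
- **For:** aryne additions have early transition states and tolerate hindered phenoxides at room temperature. The ether oxygen on A5 directs the nucleophile to the distal carbon A1 by induction, as required. The route is convergent and needs one step from phenol 14 where the chosen route needs three.
- **Against:** compound A3 is again a pentasubstituted arene with silyl, triflate and prenyl groups on three adjacent carbons, so the regiochemical problem of ring A is moved, not solved. The prenyl group on A2 sterically opposes attack at A1 while the electronics favour it. An aryne next to a prenyl group, and in the presence of the prenyl and chromene alkenes of the phenoxide, can be consumed by ene reactions. The aryl anion must capture carbon dioxide faster than a proton, while the phenoxide is reversibly carbonated by the same gas. The four acetal ethers of compound A4 have to be removed by acid while the carboxyl is free, which invites decarboxylation.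
- **Comparison:** in convergence and in handling the hindered ether this alternative is at least as strong. The chosen route offers unambiguous placement of all five ring A substituents from the connectivity of its partners, no high-energy intermediate beside two prenyl groups, and a carboxyl that stays an ester until the acid-sensitive stage is over.

Alternative 3: Late double Claisen rearrangement on a bare ring B.
- **Disconnection:** the B1–prenyl bond and the B4–C and O–C bonds of the pyran. The precursor is depsidone compound A5, in which B1 and B4 carry hydrogen, the B2 oxygen a 1,1-dimethylallyl group and the B3 oxygen a 1,1-dimethylpropargyl group.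
- **Forward key step:** on heating, the allyl ether rearranges to B1 and appears there as a prenyl group. The propargyl ether rearranges to B4, and a hydrogen shift and oxa-6π closure then build the chromene, giving compound A6, the A3 methoxymethyl ether of the target.
- **For:** each ether has only one free ortho position, so both rearrangements are regiochemically fixed, and the propargyl ether route to 2,2-dimethylchromenes is well established. Ring B stays simple while the ether and lactone are made, so the ether oxygen on B6 has a hydrogen beside it and is much less hindered. Ring B needs fewer protecting-group operations.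
- **Against:** two different tertiary ethers must be placed on the adjacent oxygens B2 and B3 in the presence of the lactone; the allyl ether is normally reached by semihydrogenation of a propargyl ether, which forces a stepwise, differentiated sequence. Tertiary allyl aryl ethers ionise or lose their five-carbon unit on heating. The B2 phenol freed by the first rearrangement sits beside both the new prenyl group and the allene of the second cascade and can add to either. All of this happens on the most advanced intermediate, and the construction of ring A and of the ether is left open.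
- **Comparison:** in step economy on ring B this alternative is stronger. The chosen route decorates ring B at the start, on an inexpensive quinone, where a moderate step costs little, and keeps the last stages to deprotection and ring closure.

Key step: step 11

## Route

Assumption (remark on the chemistry): hydroxyquinones 9 and 10 are drawn as their 6-hydroxy-5,8-dione (para-quinone) tautomers, and diene 5 as the (1Z,3Z) isomer; the geometry at C1 of 5 is irrelevant because this carbon becomes the ketal carbon of the cycloadduct.

Step 1
Reactants: 1 methyl acetoacetate; 2 1-bromo-3-methylbut-2-ene (prenyl bromide)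
Product: 3 methyl 7-methyl-3-oxooct-6-enoate
Conditions: NaH, THF, 0 °C; n-BuLi, 0 °C; 2, 0 °C to rt; aq. HCl
Reagents that add atoms: none
Why: γ-Alkylation of the acetoacetate dianion: the second, less stabilised carbanion on the terminal methyl is the more nucleophilic and takes the primary allylic bromide by SN2, while the α-position stays protected as the enolate.

Step 2
Reactants: 3 methyl 7-methyl-3-oxooct-6-enoate
Product: 4 methyl (2E)-7-methyl-3-(trimethylsilyloxy)octa-2,6-dienoate
Conditions: Me3SiCl, Et3N, hexane, rt
Reagents that add atoms: chlorotrimethylsilane, C[Si](C)(C)Cl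
Why: O-Silylation of the enolised β-keto ester under amine base should give the conjugated silyl enol ether; its alkene geometry is of no consequence because this bond becomes the C2–C3 single bond of the diene.

Step 3
Reactants: 4 methyl (2E)-7-methyl-3-(trimethylsilyloxy)octa-2,6-dienoate
Product: 5 (1Z,3Z)-1-methoxy-7-methyl-1,3-bis(trimethylsilyloxy)octa-1,3,6-triene
Conditions: LiN(i-Pr)2, THF, −78 °C; Me3SiCl, −78 °C to rt; filtered under argon and used crude
Reagents that add atoms: chlorotrimethylsilane, C[Si](C)(C)Cl
Why: Kinetic γ-deprotonation of the vinylogous ester gives the extended dienolate, which is silylated on oxygen to the silyl ketene acetal; the CH2 of the prenyl group should end up trans to C2 (3Z) to avoid allylic strain, and this is the geometry that can reach the s-cis conformer.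

Step 4
Reactants: 6 2,5-dihydroxy-1,4-benzoquinone; 7 3-methylbut-2-enal
Product: 9 6-hydroxy-2,2-dimethyl-2H-chromene-5,8-dione, via alkylidene trione 8 (not isolated)
Conditions: ethylenediammonium diacetate (10 mol %), EtOH, 80 °C; 7 added slowly to 6 (2 equiv)
Reagents that add atoms: none
Why: Knoevenagel condensation at the vinylogous acid carbon of 6 gives 1-oxatriene 8, which closes by oxa-6π electrocyclisation to the 2H-pyran; closure on either flanking oxygen leads to the same tautomeric pair, and the excess of 6 holds back a second annulation at the remaining CH.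

Step 5
Reactants: 9 6-hydroxy-2,2-dimethyl-2H-chromene-5,8-dione; 2 1-bromo-3-methylbut-2-ene
Product: 10 6-hydroxy-2,2-dimethyl-7-(3-methylbut-2-en-1-yl)-2H-chromene-5,8-dione
Conditions: LiH, DMSO, rt; 2, NaI (cat.), rt to 45 °C
Reagents that add atoms: none
Why: C-Alkylation of the ambident hydroxyquinone anion, the reaction type used to prenylate 2-hydroxy-1,4-quinones: the lithium counter-ion stays on oxygen and steers the allylic bromide to C7, the only nucleophilic ring carbon.

Step 6
Reactants: 10 6-hydroxy-2,2-dimethyl-7-(3-methylbut-2-en-1-yl)-2H-chromene-5,8-dione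
Product: 11 2,2-dimethyl-7-(3-methylbut-2-en-1-yl)-6-(prop-2-en-1-yloxy)-2H-chromene-5,8-dione
Conditions: allyl bromide, K2CO3, DMF, rt
Reagents that add atoms: allyl bromide, C=CCBr
Why: With C7 now blocked, alkylation of the vinylogous acid under carbonate base should take place on oxygen and give the para-quinone vinylogous ester; this marks the oxygen that will carry ring A while the two quinone carbonyls stay distinct from it.

Step 7
Reactants: 11 2,2-dimethyl-7-(3-methylbut-2-en-1-yl)-6-(prop-2-en-1-yloxy)-2H-chromene-5,8-dione
Product: 13 5,8-bis(methoxymethoxy)-2,2-dimethyl-7-(3-methylbut-2-en-1-yl)-6-(prop-2-en-1-yloxy)-2H-chromene, via 5,8-dihydroxy hydroquinone 12 (not isolated)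
Conditions: Na2S2O4, EtOAc/H2O, rt, under argon; then NaH, MeOCH2Cl, DMF, 0 °C to rt
Reagents that add atoms: chloromethyl methyl ether, COCCl
Why: Dithionite reduces the quinone to hydroquinone 12, whose two new phenols are capped at once as methoxymethyl ethers (Williamson alkylation) before air can reoxidise them; the allyl ether, prenyl group and chromene are untouched.

Step 8
Reactants: 13 5,8-bis(methoxymethoxy)-2,2-dimethyl-7-(3-methylbut-2-en-1-yl)-6-(prop-2-en-1-yloxy)-2H-chromene
Product: 14 5,8-bis(methoxymethoxy)-2,2-dimethyl-7-(3-methylbut-2-en-1-yl)-2H-chromen-6-ol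
Conditions: Pd(PPh3)4 (5 mol %), K2CO3, MeOH, rt, under argon
Reagents that add atoms: none
Why: Zerovalent palladium ionises the aryl allyl ether to a π-allyl complex (Tsuji–Trost), which methanol intercepts, freeing only the C6 phenol; acetal ethers and the trisubstituted and cyclic alkenes are inert.

Step 9
Reactants: 14 5,8-bis(methoxymethoxy)-2,2-dimethyl-7-(3-methylbut-2-en-1-yl)-2H-chromen-6-ol; 15 trichloroethylene
Product: 16 6-{[(E)-1,2-dichloroethenyl]oxy}-5,8-bis(methoxymethoxy)-2,2-dimethyl-7-(3-methylbut-2-en-1-yl)-2H-chromene
Conditions: KH, THF, 0 °C; 15, −50 °C to rt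
Reagents that add atoms: none
Why: The potassium phenoxide removes HCl from 15 and adds in anti fashion to the dichloroacetylene so formed, which should give the (E)-1,2-dichlorovinyl ether; ring B has no free position, so only oxygen can react.

Step 10
Reactants: 16 6-{[(E)-1,2-dichloroethenyl]oxy}-5,8-bis(methoxymethoxy)-2,2-dimethyl-7-(3-methylbut-2-en-1-yl)-2H-chromene; 17 allyl chloroformate (prop-2-en-1-yl carbonochloridate)
Product: 20 prop-2-en-1-yl 3-{[5,8-bis(methoxymethoxy)-2,2-dimethyl-7-(3-methylbut-2-en-1-yl)-2H-chromen-6-yl]oxy}prop-2-ynoate, via chloroethynyl aryl ether 18 (not isolated), via lithium aryloxyacetylide 19 (not isolated)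
Conditions: n-BuLi (2.3 equiv), THF, −78 to −40 °C; then added to 17 (2 equiv), THF, −78 °C
Reagents that add atoms: none
Why: Deprotonation and loss of LiCl give chloroalkyne 18, chlorine–lithium exchange with the second equivalent of n-BuLi gives acetylide 19, and C-acylation by 17 under inverse addition should give the ynoate; this is the standard route from dichlorovinyl ethers to ynol ethers.

Step 11
Reactants: 5 (1Z,3Z)-1-methoxy-7-methyl-1,3-bis(trimethylsilyloxy)octa-1,3,6-triene; 20 prop-2-en-1-yl 3-{[5,8-bis(methoxymethoxy)-2,2-dimethyl-7-(3-methylbut-2-en-1-yl)-2H-chromen-6-yl]oxy}prop-2-ynoate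
Product: 22 prop-2-en-1-yl 2-{[5,8-bis(methoxymethoxy)-2,2-dimethyl-7-(3-methylbut-2-en-1-yl)-2H-chromen-6-yl]oxy}-4,6-dihydroxy-3-(3-methylbut-2-en-1-yl)benzoate, via bis-silylated cyclohexa-1,4-diene cycloadduct 21 (not isolated)
Conditions: 5 (2.5 equiv), toluene, 100 °C, sealed tube; then 10% aq. citric acid, THF, rt
Reagents that add atoms: none
Why: Normal-demand [4+2] cycloaddition, concerted but asynchronous: the prenyl-bearing terminus C4 of 5, which has the largest HOMO coefficient, bonds to the β-carbon of 20 (the carbon carrying the aryloxy group, future A1), and the ketene acetal carbon C1 bonds to the α-carbon (future A6). The closest known reaction type is the cycloaddition–aromatisation of 1-alkoxy-1,3-bis(silyloxy)butadienes with acetylenic esters to 2,4-dihydroxybenzoates; the aryloxy substituent on the alkyne is the only element added to it. Ring A is closed by the cycloaddition itself, the bonds A1–A2 and A5–A6 being formed together from the s-cis conformer of the diene. Cycloadduct 21 is a cyclohexa-1,4-diene with a mixed methyl silyl ketal on A5 and a silyl enol ether on A3; dilute acid removes the methoxy group and both silyl groups and the ring aromatises by tautomerisation, leaving hydroxyls on A3 and A5. No stereocentre is set, since the two sp3 carbons of 21 (A2 and A5) are erased on aromatisation. The step needs regioselectivity, secured by the match between the ester-polarised alkyne (whose β-carbon stays the acceptor site, as in β-alkoxyacrylates) and the ketene acetal end of the diene, and chemoselectivity, which follows because the prenyl, chromene and allyl alkenes are unactivated. Because the aryloxy group lowers the dienophilicity, heating in toluene with excess 5 is planned; the linear alkyne keeps the di-ortho-substituted aryl group away from the bond-forming carbons, and an aryl ynol ether has no β-hydrogen through which it could fragment on heating.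

Step 12
Reactants: 22 prop-2-en-1-yl 2-{[5,8-bis(methoxymethoxy)-2,2-dimethyl-7-(3-methylbut-2-en-1-yl)-2H-chromen-6-yl]oxy}-4,6-dihydroxy-3-(3-methylbut-2-en-1-yl)benzoate
Product: 23 prop-2-en-1-yl 2-{[5,8-dihydroxy-2,2-dimethyl-7-(3-methylbut-2-en-1-yl)-2H-chromen-6-yl]oxy}-4,6-dihydroxy-3-(3-methylbut-2-en-1-yl)benzoate
Conditions: HCl (1 M in MeOH), rt to 35 °C
Reagents that add atoms: none
Why: Acid-catalysed acetal exchange with methanol removes both methoxymethyl ethers; the carboxyl is still an ester, so the trioxygenated ring A cannot decarboxylate, and the low acid strength and temperature are chosen to spare the ortho-prenyl phenols.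

Step 13
Reactants: 23 prop-2-en-1-yl 2-{[5,8-dihydroxy-2,2-dimethyl-7-(3-methylbut-2-en-1-yl)-2H-chromen-6-yl]oxy}-4,6-dihydroxy-3-(3-methylbut-2-en-1-yl)benzoate
Product: 24 2-{[5,8-dihydroxy-2,2-dimethyl-7-(3-methylbut-2-en-1-yl)-2H-chromen-6-yl]oxy}-4,6-dihydroxy-3-(3-methylbut-2-en-1-yl)benzoic acid
Conditions: Pd(PPh3)4 (5 mol %), morpholine (10 equiv), THF, rt; pH 4 buffer work-up, used at once
Reagents that add atoms: none
Why: Tsuji–Trost deallylation: zerovalent palladium ionises the allyl ester and the excess of morpholine captures the allyl unit, releasing the acid under neutral conditions that leave the phenols, prenyl groups and chromene alone.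

Step 14
Reactants: 24 2-{[5,8-dihydroxy-2,2-dimethyl-7-(3-methylbut-2-en-1-yl)-2H-chromen-6-yl]oxy}-4,6-dihydroxy-3-(3-methylbut-2-en-1-yl)benzoic acid
Product: 25 target depsidone CNP0263700.0 (lactone from the A6 carboxyl to the B5 oxygen; hydroxyls on A3, A5 and B2; prenyl groups on A2 and B1; 2,2-dimethyl-2H-pyran fused at B3/B4)
Conditions: N,N'-dicyclohexylcarbodiimide, 4-(dimethylamino)pyridine (cat.), CH2Cl2/THF (2 mM), 0 °C to rt
Reagents that add atoms: none
Why: Carbodiimide lactonisation: the activated carboxyl is attacked by the B5 hydroxyl through a seven-membered transition state; no other hydroxyl can reach the carboxyl intramolecularly, and high dilution disfavours intermolecular esters.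

## Compound list

1 | methyl acetoacetate | COC(=O)CC(C)=O | starting material
2 | 1-bromo-3-methylbut-2-ene (prenyl bromide) | CC(C)=CCBr | starting material
3 | methyl 7-methyl-3-oxooct-6-enoate | COC(=O)CC(=O)CCC=C(C)C | intermediate
4 | methyl (2E)-7-methyl-3-(trimethylsilyloxy)octa-2,6-dienoate | COC(=O)/C=C(/O[Si](C)(C)C)CCC=C(C)C | intermediate
5 | (1Z,3Z)-1-methoxy-7-methyl-1,3-bis(trimethylsilyloxy)octa-1,3,6-triene | CO/C(O[Si](C)(C)C)=C/C(O[Si](C)(C)C)=C/CC=C(C)C | intermediate
6 | 2,5-dihydroxy-1,4-benzoquinone | O=C1C=C(O)C(=O)C=C1O | starting material
7 | 3-methylbut-2-enal | CC(C)=CC=O | starting material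
8 | 5-hydroxy-3-(3-methylbut-2-en-1-ylidene)cyclohex-5-ene-1,2,4-trione (not isolated) | CC(C)=CC=C1C(=O)C(=O)C=C(O)C1=O | intermediate
9 | 6-hydroxy-2,2-dimethyl-2H-chromene-5,8-dione | CC1(C)C=CC2=C(O1)C(=O)C=C(O)C2=O | intermediate
10 | 6-hydroxy-2,2-dimethyl-7-(3-methylbut-2-en-1-yl)-2H-chromene-5,8-dione | CC(C)=CCC1=C(O)C(=O)C2=C(OC(C)(C)C=C2)C1=O | intermediate
11 | 2,2-dimethyl-7-(3-methylbut-2-en-1-yl)-6-(prop-2-en-1-yloxy)-2H-chromene-5,8-dione | C=CCOC1=C(CC=C(C)C)C(=O)C2=C(C=CC(C)(C)O2)C1=O | intermediate
12 | 2,2-dimethyl-7-(3-methylbut-2-en-1-yl)-6-(prop-2-en-1-yloxy)-2H-chromene-5,8-diol (not isolated) | C=CCOc1c(CC=C(C)C)c(O)c2OC(C)(C)C=Cc2c1O | intermediate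
13 | 5,8-bis(methoxymethoxy)-2,2-dimethyl-7-(3-methylbut-2-en-1-yl)-6-(prop-2-en-1-yloxy)-2H-chromene | C=CCOc1c(CC=C(C)C)c(OCOC)c2OC(C)(C)C=Cc2c1OCOC | intermediate
14 | 5,8-bis(methoxymethoxy)-2,2-dimethyl-7-(3-methylbut-2-en-1-yl)-2H-chromen-6-ol | Oc1c(CC=C(C)C)c(OCOC)c2OC(C)(C)C=Cc2c1OCOC | intermediate
15 | trichloroethylene | ClC=C(Cl)Cl | starting material
16 | 6-{[(E)-1,2-dichloroethenyl]oxy}-5,8-bis(methoxymethoxy)-2,2-dimethyl-7-(3-methylbut-2-en-1-yl)-2H-chromene | Cl/C=C(/Cl)Oc1c(CC=C(C)C)c(OCOC)c2OC(C)(C)C=Cc2c1OCOC | intermediate
17 | allyl chloroformate (prop-2-en-1-yl carbonochloridate) | C=CCOC(=O)Cl | starting material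
18 | 6-[(chloroethynyl)oxy]-5,8-bis(methoxymethoxy)-2,2-dimethyl-7-(3-methylbut-2-en-1-yl)-2H-chromene (not isolated) | ClC#COc1c(CC=C(C)C)c(OCOC)c2OC(C)(C)C=Cc2c1OCOC | intermediate
19 | lithium 2-{[5,8-bis(methoxymethoxy)-2,2-dimethyl-7-(3-methylbut-2-en-1-yl)-2H-chromen-6-yl]oxy}ethynide (not isolated) | [Li]C#COc1c(CC=C(C)C)c(OCOC)c2OC(C)(C)C=Cc2c1OCOC | intermediate
20 | prop-2-en-1-yl 3-{[5,8-bis(methoxymethoxy)-2,2-dimethyl-7-(3-methylbut-2-en-1-yl)-2H-chromen-6-yl]oxy}prop-2-ynoate | C=CCOC(=O)C#COc1c(CC=C(C)C)c(OCOC)c2OC(C)(C)C=Cc2c1OCOC | intermediate
21 | prop-2-en-1-yl 2-(aryloxy)-6-methoxy-3-(3-methylbut-2-en-1-yl)-4,6-bis(trimethylsilyloxy)cyclohexa-1,4-diene-1-carboxylate, aryl being the 6-chromenyl group of 14 (mixture of diastereomers, not isolated) | C=CCOC(=O)C1=C(Oc2c(CC=C(C)C)c(OCOC)c3OC(C)(C)C=Cc3c2OCOC)C(CC=C(C)C)C(O[Si](C)(C)C)=CC1(OC)O[Si](C)(C)C | intermediate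
22 | prop-2-en-1-yl 2-{[5,8-bis(methoxymethoxy)-2,2-dimethyl-7-(3-methylbut-2-en-1-yl)-2H-chromen-6-yl]oxy}-4,6-dihydroxy-3-(3-methylbut-2-en-1-yl)benzoate | C=CCOC(=O)c1c(O)cc(O)c(CC=C(C)C)c1Oc1c(CC=C(C)C)c(OCOC)c2OC(C)(C)C=Cc2c1OCOC | intermediate
23 | prop-2-en-1-yl 2-{[5,8-dihydroxy-2,2-dimethyl-7-(3-methylbut-2-en-1-yl)-2H-chromen-6-yl]oxy}-4,6-dihydroxy-3-(3-methylbut-2-en-1-yl)benzoate | C=CCOC(=O)c1c(O)cc(O)c(CC=C(C)C)c1Oc1c(CC=C(C)C)c(O)c2OC(C)(C)C=Cc2c1O | intermediate
24 | 2-{[5,8-dihydroxy-2,2-dimethyl-7-(3-methylbut-2-en-1-yl)-2H-chromen-6-yl]oxy}-4,6-dihydroxy-3-(3-methylbut-2-en-1-yl)benzoic acid | OC(=O)c1c(O)cc(O)c(CC=C(C)C)c1Oc1c(CC=C(C)C)c(O)c2OC(C)(C)C=Cc2c1O | intermediate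
25 | target depsidone CNP0263700.0 (lactone from the A6 carboxyl to the B5 oxygen; hydroxyls on A3, A5 and B2; prenyl on A2 and B1; 2,2-dimethyl-2H-pyran on B3/B4) | CC(C)=CCc1c(O)c2c(c3c1Oc1c(CC=C(C)C)c(O)cc(O)c1C(=O)O3)C=CC(C)(C)O2 | target

## Step count and least certain steps

Total: 14 steps. Longest linear sequence: 11 steps (steps 4 to 14, from quinone 6); the diene branch (steps 1 to 3) joins at step 11.

**Step 11 (key step).** The aryloxy group donates into the alkyne, so cycloaddition may be slower than thermal desilylation or silyl migration of diene 5. Alternatively, the first bond may form without ring closure, after which expulsion of the aryloxide (addition–elimination) would destroy the ether.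
Fallback, from diene 5 and phenol 14, returning at 23: ring A is built first with a halogen on A1 and the ether is made afterwards. Diene 5 is heated in toluene (60–80 °C, then dilute acid) with allyl 3-bromopropiolate F1 (made by AgNO3-catalysed bromination of the terminal alkynoate with N-bromosuccinimide), a more reactive dienophile of the same polarity. This should give allyl 2-bromo-4,6-dihydroxy-3-(3-methylbut-2-en-1-yl)benzoate F2. NaH and MeOCH2Cl convert it into the bis(methoxymethyl) ether F3. Copper-catalysed Ullmann ether coupling of F3 with phenol 14 (CuI, picolinic acid, K3PO4, DMSO, 90 °C) would give the tetrakis(methoxymethyl) diaryl ether allyl ester F4, and HCl in MeOH then gives 23. This brings back the hindered aryl–oxygen coupling that the main plan avoids, although the ortho ester should assist the copper step.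

**Step 10.** The acetylide may add a second time to the newly formed ynoate, or the electrophilic push–pull ynoate may be hydrated or take up nucleophiles during work-up and chromatography.
Fallback, from phenol 14, returning at 20 (it also bypasses step 9): the potassium phenoxide of 14 (K2CO3, DMF) is added to allyl 3,3-dichloroprop-2-enoate F5 (the allyl ester of the commercial acid). Addition–elimination gives allyl 3-aryloxy-3-chloroprop-2-enoate F6 as a mixture of alkene isomers. Dehydrochlorination with LiN(SiMe3)2 in THF at −78 °C, in the manner used to turn β-keto ester enol derivatives into alkynoates, then gives 20 without any organolithium.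

**Step 5.** O-Alkylation and dialkylation of the ambident anion may compete with C-alkylation and lower the conversion to the C7-prenyl compound.
Fallback, from 9, returning at 10: 9 is allylated (allyl bromide, K2CO3, DMF) to 6-(allyloxy)-2,2-dimethyl-2H-chromene-5,8-dione F7. Heating in toluene at 110 °C brings about Claisen rearrangement to 7-allyl-6-hydroxy-2,2-dimethyl-2H-chromene-5,8-dione F8; any O-allyl isomer on the other oxygen and any C-allyl product converge on the same compound. Cross-metathesis of F8 with 2-methylbut-2-ene (second-generation Grubbs catalyst, CH2Cl2, 40 °C) then turns the allyl group into the prenyl group of 10.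

**Step 6.** The ambident vinylogous carboxylate may be alkylated on the other oxygen, giving the ortho-quinone ether, and warming could start a Claisen shift of the allyl group onto C7.
Fallback, from 10, returning at 11: the hydroxyl is first exchanged for chlorine with oxalyl chloride and catalytic DMF in CH2Cl2 at 0 °C, giving 6-chloro-2,2-dimethyl-7-(3-methylbut-2-en-1-yl)-2H-chromene-5,8-dione F9. Addition–elimination with allyl alcohol and Et3N then puts the allyloxy group on the carbon that carried chlorine, so the regiochemistry is fixed by the halide.

**Step 14.** Intermolecular acylation of the other three phenols (oligomers) or rearrangement of the activated acid to an N-acylurea may outrun the seven-membered ring closure.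
Fallback, from 16, returning at 25 (it replaces steps 10 to 14 by four steps): the acetylide from 16 is trapped with phenyl chloroformate in place of 17, giving phenyl 3-aryloxypropiolate F10, a somewhat better dienophile. Cycloaddition with 5 as in step 11 gives phenyl 2-aryloxy-4,6-dihydroxy-3-(3-methylbut-2-en-1-yl)benzoate F11. HCl in MeOH removes the acetal ethers to give the tetrahydroxy phenyl ester F12. A mild base at high dilution (i-Pr2NEt with catalytic 4-(dimethylamino)pyridine in toluene at 60 °C, or K2CO3 in MeCN) then lets the B5 phenoxide displace phenoxide intramolecularly to give 25. No free acid and no carbodiimide are involved.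

## Further compounds

F1 | step 11 | prop-2-en-1-yl 3-bromoprop-2-ynoate | C=CCOC(=O)C#CBr
F2 | step 11 | prop-2-en-1-yl 2-bromo-4,6-dihydroxy-3-(3-methylbut-2-en-1-yl)benzoate | C=CCOC(=O)c1c(O)cc(O)c(CC=C(C)C)c1Br
F3 | step 11 | prop-2-en-1-yl 2-bromo-4,6-bis(methoxymethoxy)-3-(3-methylbut-2-en-1-yl)benzoate | C=CCOC(=O)c1c(OCOC)cc(OCOC)c(CC=C(C)C)c1Br
F4 | step 11 | prop-2-en-1-yl 2-{[5,8-bis(methoxymethoxy)-2,2-dimethyl-7-(3-methylbut-2-en-1-yl)-2H-chromen-6-yl]oxy}-4,6-bis(methoxymethoxy)-3-(3-methylbut-2-en-1-yl)benzoate | C=CCOC(=O)c1c(OCOC)cc(OCOC)c(CC=C(C)C)c1Oc1c(CC=C(C)C)c(OCOC)c2OC(C)(C)C=Cc2c1OCOC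
F5 | step 10 | prop-2-en-1-yl 3,3-dichloroprop-2-enoate | C=CCOC(=O)C=C(Cl)Cl
F6 | step 10 | prop-2-en-1-yl 3-{[5,8-bis(methoxymethoxy)-2,2-dimethyl-7-(3-methylbut-2-en-1-yl)-2H-chromen-6-yl]oxy}-3-chloroprop-2-enoate (mixture of alkene isomers) | C=CCOC(=O)C=C(Cl)Oc1c(CC=C(C)C)c(OCOC)c2OC(C)(C)C=Cc2c1OCOC
F7 | step 5 | 2,2-dimethyl-6-(prop-2-en-1-yloxy)-2H-chromene-5,8-dione | C=CCOC1=CC(=O)C2=C(C=CC(C)(C)O2)C1=O
F8 | step 5 | 6-hydroxy-2,2-dimethyl-7-(prop-2-en-1-yl)-2H-chromene-5,8-dione | C=CCC1=C(O)C(=O)C2=C(OC(C)(C)C=C2)C1=O
F9 | step 6 | 6-chloro-2,2-dimethyl-7-(3-methylbut-2-en-1-yl)-2H-chromene-5,8-dione | CC(C)=CCC1=C(Cl)C(=O)C2=C(OC(C)(C)C=C2)C1=O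
F10 | step 14 | phenyl 3-{[5,8-bis(methoxymethoxy)-2,2-dimethyl-7-(3-methylbut-2-en-1-yl)-2H-chromen-6-yl]oxy}prop-2-ynoate | O=C(Oc1ccccc1)C#COc1c(CC=C(C)C)c(OCOC)c2OC(C)(C)C=Cc2c1OCOC
F11 | step 14 | phenyl 2-{[5,8-bis(methoxymethoxy)-2,2-dimethyl-7-(3-methylbut-2-en-1-yl)-2H-chromen-6-yl]oxy}-4,6-dihydroxy-3-(3-methylbut-2-en-1-yl)benzoate | O=C(Oc1ccccc1)c1c(O)cc(O)c(CC=C(C)C)c1Oc1c(CC=C(C)C)c(OCOC)c2OC(C)(C)C=Cc2c1OCOC
F12 | step 14 | phenyl 2-{[5,8-dihydroxy-2,2-dimethyl-7-(3-methylbut-2-en-1-yl)-2H-chromen-6-yl]oxy}-4,6-dihydroxy-3-(3-methylbut-2-en-1-yl)benzoate | O=C(Oc1ccccc1)c1c(O)cc(O)c(CC=C(C)C)c1Oc1c(CC=C(C)C)c(O)c2OC(C)(C)C=Cc2c1O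
A1 | alternative 1 | diaryl ether with iodine on A6, methoxymethyl ethers on A3 and A5, and phenyl carbonates on the B2 and B5 oxygens | CC(C)=CCc1c(OCOC)cc(OCOC)c(I)c1Oc1c(CC=C(C)C)c(OC(=O)Oc2ccccc2)c2OC(C)(C)C=Cc2c1OC(=O)Oc1ccccc1
A2 | alternative 1 | depsidone with a phenyl carbonate on the B2 oxygen and methoxymethyl ethers on A3 and A5 | CC(C)=CCc1c(OC(=O)Oc4ccccc4)c2c(c3c1Oc1c(CC=C(C)C)c(OCOC)cc(OCOC)c1C(=O)O3)C=CC(C)(C)O2
A3 | alternative 2 | 3,5-bis(methoxymethoxy)-2-(3-methylbut-2-en-1-yl)-6-(trimethylsilyl)phenyl trifluoromethanesulfonate | CC(C)=CCc1c(OCOC)cc(OCOC)c([Si](C)(C)C)c1OS(=O)(=O)C(F)(F)F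
A4 | alternative 2 | 2-{[5,8-bis(methoxymethoxy)-2,2-dimethyl-7-(3-methylbut-2-en-1-yl)-2H-chromen-6-yl]oxy}-4,6-bis(methoxymethoxy)-3-(3-methylbut-2-en-1-yl)benzoic acid | OC(=O)c1c(OCOC)cc(OCOC)c(CC=C(C)C)c1Oc1c(CC=C(C)C)c(OCOC)c2OC(C)(C)C=Cc2c1OCOC
A5 | alternative 3 | depsidone with hydrogen on B1 and B4, a 2-methylbut-3-en-2-yl ether on the B2 oxygen, a 2-methylbut-3-yn-2-yl ether on the B3 oxygen, a methoxymethyl ether on A3 and a free hydroxyl on A5 | C=CC(C)(C)Oc1cc2Oc3c(CC=C(C)C)c(OCOC)cc(O)c3C(=O)Oc2cc1OC(C)(C)C#C
A6 | alternative 3 | A3 methoxymethyl ether of the target | CC(C)=CCc1c(O)c2c(c3c1Oc1c(CC=C(C)C)c(OCOC)cc(O)c1C(=O)O3)C=CC(C)(C)O2
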